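The numbers of this flask are invented.

At the charge, the protic impurity took starting material 14.8 times as fast as the forward opening step did.

| setting | eta | beta | alpha | theta |
|---|---|---|---|---|
| starting material | 0.28 M | 0.28 M (fed, over 1.00 h) | 0.28 M | 0.28 M |
| partner | 1.20 equiv | 1.20 equiv | 1.20 equiv | 1.20 equiv (fed, over 1.00 h) |
| protic impurity | 0.280 M | 0.280 M | 0.280 M | 0.280 M |
| time | 1.0 h | 1.0 h |  | 1.0 h |
| remark | a closed flask charged with all of it at once and left for 1.0 h | a stirred flask in which starting material is dosed at a steady rate over 1.00 h without added volume, worked up at 1.0 h | one stirred flow tank at steady state, fed with the mixture as stated, mean residence time 1.0 h | a stirred flask in which partner is dosed at a steady rate over 1.00 h without added volume, worked up at 1.0 h |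

    starting material ⇌ open intermediate (K1 = 3.6, k1 = 0.011 /min)
    partner → second intermediate (k2 = 0.028 /min)
    open intermediate + second intermediate → target (k3 = 0.32 /M/min)
    2 second intermediate → homo product (k4 = 0.30 /M/min)
    starting material + second intermediate → side product A (k5 = 0.29 /M/min)
    second intermediate → side product B (k6 = 0.021 /min)
    starting material + protic impurity → quenched substrate (k7 = 0.58 /M/min)

- a doubled species enters its step squared and goes two at a time
- the stated concentrations are those of everything mixed, before any reaction; amounts are the same in each set-up
- the feed brings no volume worth counting
- run time (eta): 1.0 h

- the set-up with the highest amount of open intermediate at the outlet or at the end, in percent of the starting material put in ("none" if the first two lie within 2 percentage points) (eta / beta / alpha / theta / none)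
- amount of open intermediate at the outlet or at the end, in percent of the starting material put in, eta
- amount of open intermediate at the outlet or at the end, in percent of the starting material put in, beta
- amount of open intermediate at the outlet or at the end, in percent of the starting material put in, alpha
- amount of open intermediate at the outlet or at the end, in percent of the starting material put in, theta

Where did the starting material go? I divided one rate by another: c(starting material) stood in both and cancelled, and time dropped out. At the charged c(protic impurity) this gave 6.34 %: the opening share, forward opening over forward opening plus quenching. The route to side product A is not counted in this share, since it needs second intermediate and none was charged.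

Did that share last? Over the whole charge, protic impurity and starting material stood at 1.00 to one, so the impurity was no excess reagent on that count and its pseudo-first-order rate was good for the start. As c(protic impurity) fell, the share had to rise.

Could the equilibrium constant of 3.6, which favours the open form, come into it? In theta the relaxation half-life of the opening step alone, both ways together, was 0.822 h, while quenching alone at the charged c(protic impurity) gave starting material a half-life of 4.27 min. So I took this as kinetic, not thermodynamic, control.

With equal charges I expected open intermediate of the order of 6.34 % in each set-up, and I committed to "none" without a figure for each. There the forecast went further than I did, with 4 % for eta, 5.9 % for beta, 5.3 % for alpha and 4.7 % for theta, and also "none". Its ground was “The protic impurity quenches most of the starting material”.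

The simulation gave 3.84 % for eta, 4.59 % for beta, 5.39 % for alpha and 6.16 % for theta, so the answer was none: theta led, by 0.77 percentage points over alpha. In theta at 0.0753 h, about when half of the quenching up to the end was done (0.0753 h), quenching ran 8.6 times as fast as the forward opening step alone, which put the opening share at 10.4 % against 6.34 % at the charge. Theta ended with open intermediate and target together at 10.7 % of the starting material charged.

In the neighbour of theta with 0.70 M of protic impurity (2.50 equiv), the opening share at the charge was 2.64 %. That flask ended with 1.45 % as open intermediate and 1.44 % as target, together 2.89 %.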